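## Retrosynthetic overview

1. The epoxide is formed last: the C1 carboxyl group of a diene acid is turned into its own peroxy acid, which delivers oxygen to the ring double bond.
2. Key disconnection C8–C9 (sp3–sp2): blue-light nickel/iridium cross-electrophile coupling of a 6-(2-bromoethyl)-1,2-dioxane acid with an E-alkenyl bromide from dihydro-β-ionone (cyclohexene ring bought).
3. C6–C7: axial allylation of a six-membered peroxycarbenium ion made from a 6-hydroxy-1,2-dioxane (sets C6), then ozonolytic trimming to two carbons.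
4. 1,2-Dioxane ring: H2O2 opens a cis-β-lactone at C3 with inversion and closes onto the C6 ketone (sets C3, frees the C1 acid).
5. cis-β-Lactone from (R)-3-hydroxy-γ-butyrolactone by trans-methylation of its dianion (sets C2) and cuprate opening of an epoxide (C4–C5); ring order: oxetanone, 1,2-dioxane, epoxide.

Assumption: (R)-3-hydroxy-γ-butyrolactone is taken as a cheap commercial chiral building block (both enantiomers are sold).

Numbering: positions follow the target, C1 = carboxyl carbon, C2 = CH(CH3), C3 and C6 = dioxane carbons, C7–C12 = chain to the cyclohexane ring. The C6 descriptor reads S in 12–16 and R in 22–25 for the same spatial arrangement, because the ranking of the two carbon arms changes.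

## Route

Step 1
Reactants: 1 (4R)-4-hydroxyoxolan-2-one [(R)-3-hydroxy-γ-butyrolactone]
Product: 2 (3R,4R)-4-hydroxy-3-methyloxolan-2-one
Conditions: LiN(iPr)2 (2.2 equiv), THF, −78 → −40 °C; MeI, DMPU, −78 → −30 °C
Reagents that add atoms: iodomethane, CI
Why: Fráter–Seebach-type alkylation of the lactone dianion, in which MeI attacks the enolate face anti to the neighbouring alkoxide and so sets C2 (R) trans to the C3 oxygen.

Step 2
Reactants: 2 (3R,4R)-4-hydroxy-3-methyloxolan-2-one
Product: 4 ethyl (2R)-2-[(2R)-oxiran-2-yl]propanoate, via iodohydrin ester 3 (not isolated)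
Conditions: Me3SiI, EtOH, CH2Cl2, 0 → 23 °C; concentrate; Ag2O, MeCN, 23 °C
Reagents that add atoms: ethanol, CCO
Why: Silyl iodide cleavage of the lactone at the primary C4–O bond with esterification in situ, then silver-oxide-mediated Williamson closure of the iodohydrin to the terminal epoxide, neither stereocentre being touched.

Step 3
Reactants: 4 ethyl (2R)-2-[(2R)-oxiran-2-yl]propanoate
Product: 6 (2R,3S)-3-hydroxy-2,6-dimethylhept-6-enoic acid, via hydroxy ester 5 (not isolated)
Conditions: CH2=C(CH3)CH2MgCl (1.5 equiv), CuI (10 mol %), THF, −78 → −30 °C; then LiOH, H2O–MeOH, 23 °C; 1 M HCl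
Reagents that add atoms: 2-methylallylmagnesium chloride, CC(=C)C[Mg]Cl; lithium hydroxide, [Li+].[OH-]
Why: Copper-catalysed Grignard opening of the terminal epoxide at its CH2 carbon (SN2; the symmetric 2-methylallyl group gives one product), followed by saponification in the same flask, carries both stereocentres through to the syn acid.

Step 4
Reactants: 6 (2R,3S)-3-hydroxy-2,6-dimethylhept-6-enoic acid
Product: 8 (3R,4S)-3-methyl-4-(3-methylbut-3-en-1-yl)oxetan-2-one, via mixed anhydride 7 (not isolated)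
Conditions: PhSO2Cl, pyridine, 0 °C
Reagents that add atoms: none
Why: β-Lactonisation by carboxyl-group activation (mixed sulfonic anhydride), in which the C3 hydroxyl attacks the activated carbonyl, so the C3–O bond is kept and the syn acid gives the cis-β-lactone.

Step 5
Reactants: 8 (3R,4S)-3-methyl-4-(3-methylbut-3-en-1-yl)oxetan-2-one
Product: 9 (3R,4S)-3-methyl-4-(3-oxobutyl)oxetan-2-one
Conditions: O3, CH2Cl2, −78 °C; Me2S, −78 → 23 °C
Reagents that add atoms: ozone, [O-][O+]=O
Why: Ozonolysis of the 1,1-disubstituted alkene with reductive work-up unmasks the C6 methyl ketone, the β-lactone being inert to ozone and dimethyl sulfide at low temperature.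

Step 6
Reactants: 9 (3R,4S)-3-methyl-4-(3-oxobutyl)oxetan-2-one
Product: 11 (2R)-2-[(3R)-6-hydroxy-6-methyl-1,2-dioxan-3-yl]propanoic acid (both C6 epimers), via ketone perhydrate 10 (not isolated)
Conditions: H2O2 (anhydrous, Et2O, 3 equiv), Yb(OTf)3 (10 mol %), Et2O–MeCN, 0 → 23 °C
Reagents that add atoms: hydrogen peroxide, OO
Why: Proposed new method: H2O2 and the Lewis acid reversibly convert the ketone into its perhydrate, whose terminal OOH attacks the activated β-lactone at C3 in a 6-exo-tet SN2 displacement with alkyl–oxygen cleavage, so that the carboxylate is the leaving group, C3 is inverted to R and the 1,2-dioxane closes as its peroxyhemiketal (direct attack of H2O2 at C3 followed by closure onto the ketone leads to the same product); the closest known reactions are the neutral hydrolysis of β-butyrolactone by alkyl–oxygen fission with inversion and the Lewis-acid perhydrolysis of oxetanes by H2O2 at the more substituted carbon with inversion.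

Step 7
Reactants: 11 (2R)-2-[(3R)-6-hydroxy-6-methyl-1,2-dioxan-3-yl]propanoic acid (both C6 epimers)
Product: 12 (2R)-2-[(3R,6S)-6-methyl-6-(prop-2-en-1-yl)-1,2-dioxan-3-yl]propanoic acid
Conditions: CH2=CHCH2SiMe3 (4 equiv), Me3SiOTf (0.3 equiv), CH2Cl2, −78 → −40 °C; aqueous work-up
Reagents that add atoms: allyltrimethylsilane, C=CC[Si](C)(C)C
Why: Hosomi–Sakurai allylation of the six-membered peroxycarbenium ion, which reacts through the half-chair with the C3 side chain pseudo-equatorial by axial attack, so that the allyl group ends up cis to the C3 side chain with the methyl equatorial, which is the C6 configuration of the target.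

Step 8
Reactants: 12 (2R)-2-[(3R,6S)-6-methyl-6-(prop-2-en-1-yl)-1,2-dioxan-3-yl]propanoic acid
Product: 14 (2R)-2-[(3R,6S)-6-(2-hydroxyethyl)-6-methyl-1,2-dioxan-3-yl]propanoic acid, via aldehyde 13 (not isolated)
Conditions: O3, CH2Cl2, −78 °C; Me2S; then NaBH4, MeOH, 0 °C
Reagents that add atoms: ozone, [O-][O+]=O
Why: Ozonolysis of the terminal alkene with reductive work-up and borohydride reduction of the aldehyde, conditions under which the dialkyl peroxide and the acid survive and no stereocentre is touched.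

Step 9
Reactants: 14 (2R)-2-[(3R,6S)-6-(2-hydroxyethyl)-6-methyl-1,2-dioxan-3-yl]propanoic acid
Product: 16 (2R)-2-[(3R,6S)-6-(2-bromoethyl)-6-methyl-1,2-dioxan-3-yl]propanoic acid, via tosylate 15 (not isolated)
Conditions: TsCl, pyridine, CH2Cl2, 0 °C; aq. NaHCO3; then LiBr, acetone, 45 °C
Reagents that add atoms: lithium bromide, [Li+].[Br-]
Why: Sulfonylation of the primary alcohol (pyridine as the only base avoids ketene formation from the transient mixed anhydride, which is hydrolysed on work-up) and Finkelstein-type SN2 displacement by bromide, with all stereocentres untouched.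

Step 10
Reactants: 17 4-(2,6,6-trimethylcyclohex-1-en-1-yl)butan-2-one (dihydro-β-ionone)
Product: 19 2-(but-3-yn-1-yl)-1,3,3-trimethylcyclohex-1-ene, via enol phosphate 18 (not isolated)
Conditions: LiN(iPr)2, THF, −78 °C; ClP(O)(OEt)2; then LiN(iPr)2 (2.3 equiv), −78 → 23 °C; H2O
Reagents that add atoms: none
Why: Negishi alkyne synthesis, in which kinetic deprotonation at the methyl group, O-phosphorylation and double deprotonation–elimination of the enol phosphate give the terminal alkyne.

Step 11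
Reactants: 19 2-(but-3-yn-1-yl)-1,3,3-trimethylcyclohex-1-ene
Product: 21 2-[(3E)-4-bromo-3-methylbut-3-en-1-yl]-1,3,3-trimethylcyclohex-1-ene, via alkenylalane 20 (not isolated)
Conditions: Me3Al (2 equiv), Cp2ZrCl2 (0.2 equiv), CH2Cl2, 0 → 23 °C; then NBS, THF, −30 °C
Reagents that add atoms: trimethylaluminium, C[Al](C)C; N-bromosuccinimide, O=C1CCC(=O)N1Br
Why: Negishi zirconium-catalysed carboalumination adds methyl and aluminium syn across the alkyne with aluminium at the terminus, and brominolysis of the C–Al bond with retention gives the E-alkenyl bromide.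

Step 12
Reactants: 16 (2R)-2-[(3R,6S)-6-(2-bromoethyl)-6-methyl-1,2-dioxan-3-yl]propanoic acid; 21 2-[(3E)-4-bromo-3-methylbut-3-en-1-yl]-1,3,3-trimethylcyclohex-1-ene
Product: 22 (2R)-2-[(3R,6R)-6-methyl-6-[(3E)-4-methyl-6-(2,6,6-trimethylcyclohex-1-en-1-yl)hex-3-en-1-yl]-1,2-dioxan-3-yl]propanoic acid
Conditions: Ir[dF(CF3)ppy]2(dtbbpy)PF6 (1 mol %), NiCl2·glyme (5 mol %), dtbbpy (5 mol %), (Me3Si)3SiH (1.2 equiv), Na2CO3 (3 equiv), DME, 450 nm LEDs, 23 °C
Reagents that add atoms: none
Why: Metallaphotoredox cross-electrophile coupling, in which the light-excited iridium complex oxidises bromide, the bromine atom generates the silyl radical, this abstracts bromine from 16 much faster than it attacks the O–O bond, and the primary C8 radical is captured by nickel that has inserted into the alkenyl bromide, so that reductive elimination forms C8–C9 with the E geometry retained and no stereocentre touched.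

Step 13
Reactants: 22 (2R)-2-[(3R,6R)-6-methyl-6-[(3E)-4-methyl-6-(2,6,6-trimethylcyclohex-1-en-1-yl)hex-3-en-1-yl]-1,2-dioxan-3-yl]propanoic acid
Product: 25 (2R)-2-[(3R,6R)-6-methyl-6-[(3E)-4-methyl-6-[(1S,6R)-2,2,6-trimethyl-7-oxabicyclo[4.1.0]heptan-1-yl]hex-3-en-1-yl]-1,2-dioxan-3-yl]propanoic acid, via acyl imidazole 23 (not isolated), via peroxy acid 24 (not isolated)
Conditions: CDI, CH2Cl2, 23 °C; H2O2 (anhydrous, Et2O), 0 °C; then CH2Cl2 (0.5 mM), 23 °C
Reagents that add atoms: hydrogen peroxide, OO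
Why: Proposed new method: the acid is converted into its own peroxy acid and, at high dilution, the peroxy oxygen is delivered intramolecularly through a 15- to 16-membered butterfly transition state to the most electron-rich (tetrasubstituted) double bond, the tether formed by the two cis-disposed arms of the (3R,6R)-dioxane and the rigid E-olefin being expected to fold over one face only and so give the (1S,6R)-epoxide; the closest known reaction is the internal epoxidation of polyunsaturated fatty acids by their own peroxy acids through a ring of the same size, which selects one remote double bond but has not been used to select a face.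

## Compound list

1 | (4R)-4-hydroxyoxolan-2-one [(R)-3-hydroxy-γ-butyrolactone] | O=C1C[C@@H](O)CO1 | starting material
2 | (3R,4R)-4-hydroxy-3-methyloxolan-2-one | C[C@H]1C(=O)OC[C@@H]1O | intermediate
3 | ethyl (2R,3R)-3-hydroxy-4-iodo-2-methylbutanoate | CCOC(=O)[C@H](C)[C@@H](O)CI | intermediate
4 | ethyl (2R)-2-[(2R)-oxiran-2-yl]propanoate | CCOC(=O)[C@H](C)[C@@H]1CO1 | intermediate
5 | ethyl (2R,3S)-3-hydroxy-2,6-dimethylhept-6-enoate | CCOC(=O)[C@H](C)[C@@H](O)CCC(C)=C | intermediate
6 | (2R,3S)-3-hydroxy-2,6-dimethylhept-6-enoic acid | OC(=O)[C@H](C)[C@@H](O)CCC(C)=C | intermediate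
7 | benzenesulfonic (2R,3S)-3-hydroxy-2,6-dimethylhept-6-enoic anhydride | O=C(OS(=O)(=O)c1ccccc1)[C@H](C)[C@@H](O)CCC(C)=C | intermediate
8 | (3R,4S)-3-methyl-4-(3-methylbut-3-en-1-yl)oxetan-2-one | C[C@H]1C(=O)O[C@H]1CCC(C)=C | intermediate
9 | (3R,4S)-3-methyl-4-(3-oxobutyl)oxetan-2-one | C[C@H]1C(=O)O[C@H]1CCC(C)=O | intermediate
10 | (3R,4S)-4-(3-hydroperoxy-3-hydroxybutyl)-3-methyloxetan-2-one | C[C@H]1C(=O)O[C@H]1CCC(C)(O)OO | intermediate
11 | (2R)-2-[(3R)-6-hydroxy-6-methyl-1,2-dioxan-3-yl]propanoic acid (both C6 epimers) | CC1(O)CC[C@H]([C@@H](C)C(=O)O)OO1 | intermediate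
12 | (2R)-2-[(3R,6S)-6-methyl-6-(prop-2-en-1-yl)-1,2-dioxan-3-yl]propanoic acid | C=CC[C@]1(C)CC[C@H]([C@@H](C)C(=O)O)OO1 | intermediate
13 | (2R)-2-[(3R,6S)-6-methyl-6-(2-oxoethyl)-1,2-dioxan-3-yl]propanoic acid | O=CC[C@]1(C)CC[C@H]([C@@H](C)C(=O)O)OO1 | intermediate
14 | (2R)-2-[(3R,6S)-6-(2-hydroxyethyl)-6-methyl-1,2-dioxan-3-yl]propanoic acid | OCC[C@]1(C)CC[C@H]([C@@H](C)C(=O)O)OO1 | intermediate
15 | (2R)-2-[(3R,6S)-6-methyl-6-[2-(4-methylbenzenesulfonyloxy)ethyl]-1,2-dioxan-3-yl]propanoic acid | Cc1ccc(cc1)S(=O)(=O)OCC[C@]1(C)CC[C@H]([C@@H](C)C(=O)O)OO1 | intermediate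
16 | (2R)-2-[(3R,6S)-6-(2-bromoethyl)-6-methyl-1,2-dioxan-3-yl]propanoic acid | BrCC[C@]1(C)CC[C@H]([C@@H](C)C(=O)O)OO1 | intermediate
17 | 4-(2,6,6-trimethylcyclohex-1-en-1-yl)butan-2-one (dihydro-β-ionone) | CC(=O)CCC1=C(C)CCCC1(C)C | starting material
18 | diethyl 4-(2,6,6-trimethylcyclohex-1-en-1-yl)but-1-en-2-yl phosphate | C=C(CCC1=C(C)CCCC1(C)C)OP(=O)(OCC)OCC | intermediate
19 | 2-(but-3-yn-1-yl)-1,3,3-trimethylcyclohex-1-ene | C#CCCC1=C(C)CCCC1(C)C | intermediate
20 | dimethyl[(1E)-2-methyl-4-(2,6,6-trimethylcyclohex-1-en-1-yl)but-1-en-1-yl]alumane | C/C(=C\[Al](C)C)CCC1=C(C)CCCC1(C)C | intermediate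
21 | 2-[(3E)-4-bromo-3-methylbut-3-en-1-yl]-1,3,3-trimethylcyclohex-1-ene | C/C(=C\Br)CCC1=C(C)CCCC1(C)C | intermediate
22 | (2R)-2-[(3R,6R)-6-methyl-6-[(3E)-4-methyl-6-(2,6,6-trimethylcyclohex-1-en-1-yl)hex-3-en-1-yl]-1,2-dioxan-3-yl]propanoic acid | C/C(=C\CC[C@]1(C)CC[C@H]([C@@H](C)C(=O)O)OO1)CCC1=C(C)CCCC1(C)C | intermediate
23 | (2R)-1-(1H-imidazol-1-yl)-2-[(3R,6R)-6-methyl-6-[(3E)-4-methyl-6-(2,6,6-trimethylcyclohex-1-en-1-yl)hex-3-en-1-yl]-1,2-dioxan-3-yl]propan-1-one | C/C(=C\CC[C@]1(C)CC[C@H]([C@@H](C)C(=O)n2ccnc2)OO1)CCC1=C(C)CCCC1(C)C | intermediate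
24 | (2R)-2-[(3R,6R)-6-methyl-6-[(3E)-4-methyl-6-(2,6,6-trimethylcyclohex-1-en-1-yl)hex-3-en-1-yl]-1,2-dioxan-3-yl]propaneperoxoic acid | C/C(=C\CC[C@]1(C)CC[C@H]([C@@H](C)C(=O)OO)OO1)CCC1=C(C)CCCC1(C)C | intermediate
25 | (2R)-2-[(3R,6R)-6-methyl-6-[(3E)-4-methyl-6-[(1S,6R)-2,2,6-trimethyl-7-oxabicyclo[4.1.0]heptan-1-yl]hex-3-en-1-yl]-1,2-dioxan-3-yl]propanoic acid | C/C(=C\CC[C@]1(C)CC[C@H]([C@@H](C)C(=O)O)OO1)CC[C@@]12O[C@]1(C)CCCC2(C)C | target

## Step count and risks

Total steps: 13. Longest linear sequence: 11 (steps 1–9, 12, 13).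

**Risk 1, step 6 (new perhydrolysis cascade).** H2O2 may attack the acyl carbon (giving a β-hydroxy peroxy acid) in place of C3, or the Lewis acid may trigger other ring openings. The fallback uses known chemistry, sets out from 6 and comes back at 11:
- Acid 6 is reduced with LiAlH4 to (2S,3S)-2,6-dimethylhept-6-ene-1,3-diol F1.
- The primary hydroxyl is tosylated selectively (TsCl, pyridine, 0 °C) to (2S,3S)-3-hydroxy-2,6-dimethylhept-6-en-1-yl 4-methylbenzenesulfonate F2.
- KOt-Bu closes this to (2S,3S)-3-methyl-2-(3-methylbut-3-en-1-yl)oxetane F3, with the C3–O bond untouched.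
- Ozonolysis (O3; Me2S) gives 4-[(2S,3S)-3-methyloxetan-2-yl]butan-2-one F4.
- The known Lewis-acid perhydrolysis of oxetanes (H2O2 in Et2O, Me3SiOTf cat., −78 → 0 °C) opens the ring at the secondary carbon with inversion to (5R,6S)-5-hydroperoxy-7-hydroxy-6-methylheptan-2-one F5.
- F5 closes spontaneously to (2S)-2-[(3R)-6-hydroxy-6-methyl-1,2-dioxan-3-yl]propan-1-ol F6.
- Oxidation with PhI(OAc)2 and catalytic TEMPO in MeCN–H2O passes through (2R)-2-[(3R)-6-hydroxy-6-methyl-1,2-dioxan-3-yl]propanal F7 and gives 11.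

**Risk 2, step 13 (new tether-directed epoxidation).** The level and the sense of facial control by the remote dioxane are unproven. The bimolecular pathway and attack at the C9–C10 double bond can compete, and the acyl imidazole could epimerise C2. The fallback uses known chemistry, sets out from 22 and comes back at 25. Buffered mCPBA (1.0 equiv, NaHCO3, CH2Cl2, −20 °C) epoxidises the tetrasubstituted double bond selectively but without facial control. Target 25 is then separated by preparative HPLC from its epoxide diastereomer (2R)-2-[(3R,6R)-6-methyl-6-[(3E)-4-methyl-6-[(1R,6S)-2,2,6-trimethyl-7-oxabicyclo[4.1.0]heptan-1-yl]hex-3-en-1-yl]-1,2-dioxan-3-yl]propanoic acid F10.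

**Risk 3, step 12 (light-driven coupling on a peroxide bearing a free acid).** The silyl radical or low-valent nickel may cleave the O–O bond, and the carboxylate may be oxidised by the excited photocatalyst. The fallback is a thermal two-electron palladium coupling, sets out from 21 and 16 and comes back at 22. Bromide 21 undergoes bromine–lithium exchange (t-BuLi, Et2O, −78 °C) to [(1E)-2-methyl-4-(2,6,6-trimethylcyclohex-1-en-1-yl)but-1-en-1-yl]lithium F8. Trapping with B(OiPr)3 and acidic work-up gives [(1E)-2-methyl-4-(2,6,6-trimethylcyclohex-1-en-1-yl)but-1-en-1-yl]boronic acid F9. F9 is joined to the primary bromide 16 by the known room-temperature alkyl Suzuki coupling (Pd(OAc)2, P(t-Bu)2Me, KOt-Bu, tert-amyl alcohol) to give 22.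

## Further compounds

F1 | step 6 | (2S,3S)-2,6-dimethylhept-6-ene-1,3-diol | OC[C@H](C)[C@@H](O)CCC(C)=C
F2 | step 6 | (2S,3S)-3-hydroxy-2,6-dimethylhept-6-en-1-yl 4-methylbenzenesulfonate | Cc1ccc(cc1)S(=O)(=O)OC[C@H](C)[C@@H](O)CCC(C)=C
F3 | step 6 | (2S,3S)-3-methyl-2-(3-methylbut-3-en-1-yl)oxetane | C[C@H]1CO[C@H]1CCC(C)=C
F4 | step 6 | 4-[(2S,3S)-3-methyloxetan-2-yl]butan-2-one | C[C@H]1CO[C@H]1CCC(C)=O
F5 | step 6 | (5R,6S)-5-hydroperoxy-7-hydroxy-6-methylheptan-2-one | CC(=O)CC[C@H]([C@@H](C)CO)OO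
F6 | step 6 | (2S)-2-[(3R)-6-hydroxy-6-methyl-1,2-dioxan-3-yl]propan-1-ol | CC1(O)CC[C@H]([C@@H](C)CO)OO1
F7 | step 6 | (2R)-2-[(3R)-6-hydroxy-6-methyl-1,2-dioxan-3-yl]propanal | CC1(O)CC[C@H]([C@@H](C)C=O)OO1
F8 | step 12 | [(1E)-2-methyl-4-(2,6,6-trimethylcyclohex-1-en-1-yl)but-1-en-1-yl]lithium | C/C(=C\[Li])CCC1=C(C)CCCC1(C)C
F9 | step 12 | [(1E)-2-methyl-4-(2,6,6-trimethylcyclohex-1-en-1-yl)but-1-en-1-yl]boronic acid | C/C(=C\B(O)O)CCC1=C(C)CCCC1(C)C
F10 | step 13 | (2R)-2-[(3R,6R)-6-methyl-6-[(3E)-4-methyl-6-[(1R,6S)-2,2,6-trimethyl-7-oxabicyclo[4.1.0]heptan-1-yl]hex-3-en-1-yl]-1,2-dioxan-3-yl]propanoic acid | C/C(=C\CC[C@]1(C)CC[C@H]([C@@H](C)C(=O)O)OO1)CC[C@]12O[C@@]1(C)CCCC2(C)C
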